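**Strategy.** Numbering: C1(Me)=C2–C3–C4(Me)–C5–C6–C7(OH)(iPr)–C8(H)–C9(O-acyl)–C10, with C10–C1 and C4–C8 bonds. The plan rests on cutting C4–C8 and C4–C3. Six carbons of the seven-membered ring (C8, C3, C2, C1 with its methyl, C10, oxygenated C9) are then the ring of an O-protected m-cresol, and quaternary C4, common to both rings, is a carbenoid carbon. An intramolecular Buchner reaction of an aryl-tethered α-diazoketone that already holds the C7 carbinol (both oxygens silylated) makes both bonds, closes the five- and the seven-membered ring, and sets C4 in one operation.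

Key step: step 9

Assumption: the sense of induction of the chiral allylsilane in step 2 is taken as drawn; if a first run shows the opposite sense, the antipodal reagent is used. For the copper–bis(oxazoline) catalyst in step 9, the sense of induction is to be established on a first run.

Step 1
Reactants: 1 m-cresol (3-methylphenol); 2 isobutyryl chloride
Product: 4 1-(2-hydroxy-4-methylphenyl)-2-methylpropan-1-one, via m-tolyl isobutyrate 3 (not isolated)
Conditions: 2 (1.1 equiv), neat, 60 °C; then AlCl3 (1.3 equiv), 140 °C; ice/aq HCl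
Reagents that add atoms: none
Why: O-acylation followed by a thermal Fries rearrangement, which at 140 °C delivers the acyl group to the less hindered ortho position (para to the methyl group) and is driven by aluminium chelation in the o-hydroxy ketone; no stereocentre is formed.

Step 2
Reactants: 4 1-(2-hydroxy-4-methylphenyl)-2-methylpropan-1-one; 5 (3aR,7aR)-2-allyl-1,3-bis(4-bromobenzyl)-2-chlorooctahydro-1H-1,3,2-benzodiazasilole (Leighton allylsilane)
Product: 7 (S)-2-(3-hydroxy-2-methylhex-5-en-3-yl)-5-methylphenol, via aryloxysilane 6 (not isolated)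
Conditions: 5 (1.5 equiv), CH2Cl2, 23–40 °C; then 1 M aq HCl, EtOAc
Reagents that add atoms: none
Why: Phenol-directed Leighton allylation of a 2-hydroxyaryl ketone: the phenol displaces chloride on the strained chiral allylsilane, the Lewis-acidic silicon binds the carbonyl and transfers allyl through a closed chair-like transition state, so the C2-symmetric diamine sets the C7 carbinol (S), a reaction type that accepts branched alkyl aryl ketones.

Step 3
Reactants: 7 (S)-2-(3-hydroxy-2-methylhex-5-en-3-yl)-5-methylphenol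
Product: 8 (S)-3-[2-(tert-butyldimethylsilyloxy)-4-methylphenyl]-2-methylhex-5-en-3-ol
Conditions: TBSCl, imidazole, DMF, 23 °C
Reagents that add atoms: tert-butyldimethylsilyl chloride, CC(C)(C)[Si](C)(C)Cl
Why: Chemoselective O-silylation of the phenol (the hindered tertiary alcohol is inert to TBSCl/imidazole); a silyl rather than an alkyl ether is used so that the later enol ether can be cleaved by fluoride instead of acid.

Step 4
Reactants: 8 (S)-3-[2-(tert-butyldimethylsilyloxy)-4-methylphenyl]-2-methylhex-5-en-3-ol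
Product: 9 tert-butyl{5-methyl-2-[(3S)-2-methyl-3-(triethylsilyloxy)hex-5-en-3-yl]phenoxy}dimethylsilane
Conditions: TESOTf, 2,6-lutidine, CH2Cl2, −78 → 23 °C
Reagents that add atoms: triethylsilyl trifluoromethanesulfonate, CC[Si](CC)(CC)OS(=O)(=O)C(F)(F)F
Why: Silyl triflate silylation of a hindered tertiary alcohol, which removes the O–H bond a carbenoid would insert into and leaves a bulky, weakly basic ether oxygen at C7.

Step 5
Reactants: 9 tert-butyl{5-methyl-2-[(3S)-2-methyl-3-(triethylsilyloxy)hex-5-en-3-yl]phenoxy}dimethylsilane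
Product: 10 (3S)-3-[2-(tert-butyldimethylsilyloxy)-4-methylphenyl]-4-methyl-3-(triethylsilyloxy)pentanal
Conditions: O3, CH2Cl2, −78 °C (Sudan III end point); then PPh3, −78 → 23 °C
Reagents that add atoms: ozone, [O-][O+]=O
Why: Ozonolysis with reductive work-up cleaves the monosubstituted alkene, which reacts far faster than the hindered silyloxyarene at −78 °C under indicator control, to the C5 aldehyde.

Step 6
Reactants: 10 (3S)-3-[2-(tert-butyldimethylsilyloxy)-4-methylphenyl]-4-methyl-3-(triethylsilyloxy)pentanal; 11 ethylmagnesium bromide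
Product: 12 (5S)-5-[2-(tert-butyldimethylsilyloxy)-4-methylphenyl]-6-methyl-5-(triethylsilyloxy)heptan-3-ol (both C3 epimers)
Conditions: THF, −78 °C; aq NH4Cl
Reagents that add atoms: none
Why: Grignard addition to the aldehyde brings in C4 and its methyl group; the new carbinol forms as an epimer mixture that is erased in the next step.

Step 7
Reactants: 12 (5S)-5-[2-(tert-butyldimethylsilyloxy)-4-methylphenyl]-6-methyl-5-(triethylsilyloxy)heptan-3-ol
Product: 13 (5S)-5-[2-(tert-butyldimethylsilyloxy)-4-methylphenyl]-6-methyl-5-(triethylsilyloxy)heptan-3-one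
Conditions: Dess–Martin periodinane, NaHCO3, CH2Cl2, 23 °C
Reagents that add atoms: none
Why: Dess–Martin oxidation of the secondary alcohol under buffered, non-basic conditions gives the β-silyloxy ethyl ketone without β-elimination.

Step 8
Reactants: 13 (5S)-5-[2-(tert-butyldimethylsilyloxy)-4-methylphenyl]-6-methyl-5-(triethylsilyloxy)heptan-3-one
Product: 15 (5S)-2-diazo-5-[2-(tert-butyldimethylsilyloxy)-4-methylphenyl]-6-methyl-5-(triethylsilyloxy)heptan-3-one, via trifluoroacetyl diketone 14 (not isolated)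
Conditions: LiN(SiMe3)2, THF, −78 °C; CF3CO2CH2CF3; aq NH4Cl; then MsN3, Et3N, H2O (1 equiv), MeCN, 23 °C
Reagents that add atoms: methanesulfonyl azide, CS(=O)(=O)N=[N+]=[N-]; 2,2,2-trifluoroethyl trifluoroacetate, O=C(OCC(F)(F)F)C(F)(F)F (atoms kept only in 14)
Why: Danheiser detrifluoroacetylative diazo transfer: kinetic enolisation occurs at the ethyl CH2 (C4) and not at C6, which is neopentyl-like next to the fully substituted C7, the enolate is trifluoroacetylated to 14, and azide transfer with loss of the trifluoroacetyl group gives the α-diazo ketone.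

Step 9
Reactants: 15 (5S)-2-diazo-5-[2-(tert-butyldimethylsilyloxy)-4-methylphenyl]-6-methyl-5-(triethylsilyloxy)heptan-3-one
Product: 17 (3S,8aR)-4-(tert-butyldimethylsilyloxy)-6,8a-dimethyl-3-(propan-2-yl)-3-(triethylsilyloxy)-3,8a-dihydroazulen-1(2H)-one, via norcaradiene 16 (not isolated)
Conditions: Cu(MeCN)4PF6 (5 mol %), 2,2'-isopropylidenebis(4-phenyl-2-oxazoline) (6 mol %, enantiomer chosen for the C4 configuration of 17), NaB[3,5-(CF3)2C6H3]4 (6 mol %), CH2Cl2, 40 °C, slow addition of 15
Reagents that add atoms: none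
Why: Loss of N2 from 15 gives a copper carbenoid at C4 that cyclopropanates the ipso–ortho C8–C3 bond of the tethered arene to norcaradiene 16, which opens by a six-electron disrotatory electrocyclic reaction (C8–C3 cleavage) to cycloheptatriene 17. The closest known reaction type is the intramolecular Buchner reaction of 2-diazo-5-arylpentan-3-ones to 8a-methyl-3,8a-dihydroazulen-1(2H)-ones under copper–bis(oxazoline) or dirhodium carboxylate catalysis. The five-membered ring closes by C4–C8 bond formation at the ipso carbon, 5-exo with respect to the attacked C8–C3 π bond, and the seven-membered ring arises by ring expansion of the arene when 16 opens (C4–C3 made, C8–C3 broken). The only new stereocentre, quaternary C4, depends on which arene face the carbenoid takes relative to C7; this is assigned to the chiral copper catalyst, helped in the substrate by the two silyloxy groups (O7 and O9) avoiding each other, which places isopropyl rather than O7 beside C9 and hence cis to the C4 methyl. Regioselectivity for C3 over C9 is secured by the ortho silyloxy substituent, the arene addition must outrun 1,2-hydride shift from the C4 methyl and 1,5 C–H insertion at the isopropyl methine (favoured by an electrophilic copper carbenoid and slow addition), and silylation of O7 excludes O–H insertion.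

Step 10
Reactants: 17 (3S,8aR)-4-(tert-butyldimethylsilyloxy)-6,8a-dimethyl-3-(propan-2-yl)-3-(triethylsilyloxy)-3,8a-dihydroazulen-1(2H)-one
Product: 18 (3R,8aR)-4-(tert-butyldimethylsilyloxy)-6,8a-dimethyl-3-(propan-2-yl)-3-(triethylsilyloxy)-3,8a-dihydroazulen-1-yl trifluoromethanesulfonate (C7 and C4 arranged as in 17)
Conditions: KN(SiMe3)2, THF, −78 °C; PhNTf2, −78 → 0 °C; aq NH4Cl
Reagents that add atoms: N-phenylbis(trifluoromethanesulfonimide), O=S(=O)(N(c1ccccc1)S(=O)(=O)C(F)(F)F)C(F)(F)F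
Why: Regiodefined enol triflate formation: the C5 ketone can enolise only towards C6 because C4 is quaternary, and O-sulfonylation of the potassium enolate at −78 °C is faster than β-elimination of the C7 silyloxy group.

Step 11
Reactants: 18 the enol triflate
Product: 19 tert-butyl{[(3R,8aS)-6,8a-dimethyl-3-(propan-2-yl)-3-(triethylsilyloxy)-3,8a-dihydroazulen-4-yl]oxy}dimethylsilane (C5=C6 alkene; C7 and C4 arranged as in 17)
Conditions: Pd(OAc)2 (5 mol %), PPh3 (10 mol %), HCO2H, Bu3N, DMF, 60 °C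
Reagents that add atoms: none
Why: Palladium-catalysed formate reduction of a vinyl triflate (oxidative addition to zerovalent palladium, formate-to-hydride exchange with loss of CO2, reductive elimination) removes the C5 oxygen under amine-buffered conditions that spare both silyl ethers.

Step 12
Reactants: 19 the silyl trienol ether
Product: 21 (3R,3aR,8aS)-6,8a-dimethyl-3-(propan-2-yl)-3-(triethylsilyloxy)-3a,8a-dihydroazulen-4(3H)-one, via ammonium enolate 20 (not isolated)
Conditions: Bu4NF (1.05 equiv), AcOH (1.5 equiv), THF, −78 → −20 °C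
Reagents that add atoms: none
Why: Fluoride cleaves the silyl enol ether, far more labile than the hindered tertiary triethylsilyl ether, and enolate 20 is protonated by acetic acid at C8 from the face opposite the C4 methyl and C7 isopropyl groups, which sets C8–H cis to O7 (trans ring fusion); the cold buffered medium preserves this kinetic centre and avoids β-elimination.

Step 13
Reactants: 21 the 2,4-dienone
Product: 23 (3R,3aR,8aS)-6,8a-dimethyl-3-(propan-2-yl)-3-(triethylsilyloxy)-3a,5,8,8a-tetrahydroazulen-4(3H)-one, via lithium dienolate 22 (not isolated)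
Conditions: Li (2.5 equiv), NH3(l)/THF, −78 °C, 10 min; then solid NH4Cl, −78 °C
Reagents that add atoms: none
Why: Dissolving-metal reduction of a linear 2,4-dienone: two-electron transfer and protonation at the δ-carbon C3 by ammonia give dienolate 22, whose kinetic protonation at the α-carbon C10 leaves the C1=C2 alkene out of conjugation (as steroidal 4,6-dien-3-ones give 5-en-3-ones), while C8 is untouched because the carbonyl is held as the dienolate and the isolated C5=C6 alkene is not reduced.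

Step 14
Reactants: 23 the β,γ-unsaturated ketone
Product: 24 (3R,3aS,4R,8aS)-6,8a-dimethyl-3-(propan-2-yl)-3-(triethylsilyloxy)-3,3a,4,5,8,8a-hexahydroazulen-4-ol
Conditions: NaBH4, CeCl3·7H2O, MeOH, −78 °C
Reagents that add atoms: none
Why: Luche-type carbonyl reduction: the small hydride attacks C9 from the face opposite the angular C4 methyl (1,3-related to C9, as in 6-oxo steroids), placing the C9 oxygen cis to that methyl and H9 cis to H8, while cerium keeps the medium non-basic so the β,γ-alkene does not move into conjugation.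

Step 15
Reactants: 24 the C9 alcohol; 25 4-(tert-butyldimethylsilyloxy)benzoic acid
Product: 27 (3R,3aS,4R,8aS)-6,8a-dimethyl-3-(propan-2-yl)-3-(triethylsilyloxy)-3,3a,4,5,8,8a-hexahydroazulen-4-yl 4-(tert-butyldimethylsilyloxy)benzoate, via mixed anhydride 26 (not isolated)
Conditions: 25, 2,4,6-trichlorobenzoyl chloride, Et3N, THF, 23 °C; then 24, DMAP, toluene, 50 °C
Reagents that add atoms: 2,4,6-trichlorobenzoyl chloride, O=C(Cl)c1c(Cl)cc(Cl)cc1Cl (atoms kept only in 26)
Why: Yamaguchi esterification: the acid is activated as mixed anhydride 26 and DMAP transfers the aroyl group to the hindered secondary C9 alcohol with retention, O7 being silylated.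

Step 16
Reactants: 27 the bis-silylated ester
Product: 28 (3R,3aS,4R,8aS)-3-hydroxy-6,8a-dimethyl-3-(propan-2-yl)-3,3a,4,5,8,8a-hexahydroazulen-4-yl 4-hydroxybenzoate
Conditions: Bu4NF (3 equiv), AcOH (3 equiv), THF, 0 → 23 °C
Reagents that add atoms: none
Why: Fluoride-mediated desilylation removes the aryl silyl ether and the tertiary triethylsilyl ether, with acetic acid buffering phenoxide and alkoxide so that the benzoate neither migrates nor is cleaved.

Step 17
Reactants: 28 the 5,6-dehydro compound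
Product: 29 (3S,3aS,4R,8aR)-3-hydroxy-6,8a-dimethyl-3-(propan-2-yl)-1,2,3,3a,4,5,8,8a-octahydroazulen-4-yl 4-hydroxybenzoate (target)
Conditions: 2-nitrobenzenesulfonyl hydrazide, Et3N, CH2Cl2, 23 °C
Reagents that add atoms: none
Why: Diimide reduction: concerted syn transfer of two hydrogens from HN=NH, made in the flask from the sulfonyl hydrazide, saturates the strained cis-disubstituted cyclopentene C5=C6 much faster than the trisubstituted C1=C2 alkene and creates no stereocentre.

**Compound list**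

1 | m-cresol (3-methylphenol) | Cc1cccc(O)c1 | starting material
2 | isobutyryl chloride | CC(C)C(=O)Cl | starting material
3 | 3-methylphenyl 2-methylpropanoate | CC(C)C(=O)Oc1cccc(C)c1 | intermediate
4 | 1-(2-hydroxy-4-methylphenyl)-2-methylpropan-1-one | CC(C)C(=O)c1ccc(C)cc1O | intermediate
5 | (3aR,7aR)-2-allyl-1,3-bis(4-bromobenzyl)-2-chlorooctahydro-1H-1,3,2-benzodiazasilole | C=CC[Si]1(Cl)N(Cc2ccc(Br)cc2)[C@@H]2CCCC[C@H]2N1Cc1ccc(Br)cc1 | starting material
6 | (3aR,7aR)-2-allyl-1,3-bis(4-bromobenzyl)-2-(2-isobutyryl-5-methylphenoxy)octahydro-1H-1,3,2-benzodiazasilole | CC(C)C(=O)c1ccc(C)cc1O[Si]2(CC=C)N(Cc3ccc(Br)cc3)[C@@H]4CCCC[C@H]4N2Cc5ccc(Br)cc5 | intermediate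
7 | (S)-2-(3-hydroxy-2-methylhex-5-en-3-yl)-5-methylphenol | C=CC[C@](O)(C(C)C)c1ccc(C)cc1O | intermediate
8 | (S)-3-[2-(tert-butyldimethylsilyloxy)-4-methylphenyl]-2-methylhex-5-en-3-ol | C=CC[C@](O)(C(C)C)c1ccc(C)cc1O[Si](C)(C)C(C)(C)C | intermediate
9 | tert-butyl{5-methyl-2-[(3S)-2-methyl-3-(triethylsilyloxy)hex-5-en-3-yl]phenoxy}dimethylsilane | C=CC[C@](O[Si](CC)(CC)CC)(C(C)C)c1ccc(C)cc1O[Si](C)(C)C(C)(C)C | intermediate
10 | (3S)-3-[2-(tert-butyldimethylsilyloxy)-4-methylphenyl]-4-methyl-3-(triethylsilyloxy)pentanal | O=CC[C@](O[Si](CC)(CC)CC)(C(C)C)c1ccc(C)cc1O[Si](C)(C)C(C)(C)C | intermediate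
11 | ethylmagnesium bromide | CC[Mg]Br | starting material
12 | (5S)-5-[2-(tert-butyldimethylsilyloxy)-4-methylphenyl]-6-methyl-5-(triethylsilyloxy)heptan-3-ol (C3 epimers) | CCC(O)C[C@](O[Si](CC)(CC)CC)(C(C)C)c1ccc(C)cc1O[Si](C)(C)C(C)(C)C | intermediate
13 | (5S)-5-[2-(tert-butyldimethylsilyloxy)-4-methylphenyl]-6-methyl-5-(triethylsilyloxy)heptan-3-one | CCC(=O)C[C@](O[Si](CC)(CC)CC)(C(C)C)c1ccc(C)cc1O[Si](C)(C)C(C)(C)C | intermediate
14 | (6S)-6-[2-(tert-butyldimethylsilyloxy)-4-methylphenyl]-1,1,1-trifluoro-3,7-dimethyl-6-(triethylsilyloxy)octane-2,4-dione | CC(C(=O)C(F)(F)F)C(=O)C[C@](O[Si](CC)(CC)CC)(C(C)C)c1ccc(C)cc1O[Si](C)(C)C(C)(C)C | intermediate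
15 | (5S)-2-diazo-5-[2-(tert-butyldimethylsilyloxy)-4-methylphenyl]-6-methyl-5-(triethylsilyloxy)heptan-3-one | CC(=[N+]=[N-])C(=O)C[C@](O[Si](CC)(CC)CC)(C(C)C)c1ccc(C)cc1O[Si](C)(C)C(C)(C)C | intermediate
16 | norcaradiene valence isomer of 17 (cyclopropane C4–C8–C3 fused to the cyclopentanone and to the silyloxy-methylcyclohexadiene) | CC1=C[C@@H]2[C@@]3(C)C(=O)C[C@](O[Si](CC)(CC)CC)(C(C)C)[C@@]23C(O[Si](C)(C)C(C)(C)C)=C1 | intermediate
17 | (3S,8aR)-4-(tert-butyldimethylsilyloxy)-6,8a-dimethyl-3-(propan-2-yl)-3-(triethylsilyloxy)-3,8a-dihydroazulen-1(2H)-one | CC1=CC(O[Si](C)(C)C(C)(C)C)=C2[C@@](O[Si](CC)(CC)CC)(C(C)C)CC(=O)[C@]2(C)C=C1 | intermediate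
18 | (3R,8aR)-4-(tert-butyldimethylsilyloxy)-6,8a-dimethyl-3-(propan-2-yl)-3-(triethylsilyloxy)-3,8a-dihydroazulen-1-yl trifluoromethanesulfonate | CC1=CC(O[Si](C)(C)C(C)(C)C)=C2[C@@](O[Si](CC)(CC)CC)(C(C)C)C=C(OS(=O)(=O)C(F)(F)F)[C@]2(C)C=C1 | intermediate
19 | tert-butyl{[(3R,8aS)-6,8a-dimethyl-3-(propan-2-yl)-3-(triethylsilyloxy)-3,8a-dihydroazulen-4-yl]oxy}dimethylsilane | CC1=CC(O[Si](C)(C)C(C)(C)C)=C2[C@@](O[Si](CC)(CC)CC)(C(C)C)C=C[C@]2(C)C=C1 | intermediate
20 | tetrabutylammonium enolate of 21 (C9 oxido, C8=C9) | CC1=CC([O-])=C2[C@@](O[Si](CC)(CC)CC)(C(C)C)C=C[C@]2(C)C=C1.CCCC[N+](CCCC)(CCCC)CCCC | intermediate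
21 | (3R,3aR,8aS)-6,8a-dimethyl-3-(propan-2-yl)-3-(triethylsilyloxy)-3a,8a-dihydroazulen-4(3H)-one | CC1=CC(=O)[C@H]2[C@@](O[Si](CC)(CC)CC)(C(C)C)C=C[C@]2(C)C=C1 | intermediate
22 | lithium dienolate of 23 (O–C9=C10–C1=C2) | [Li]OC1=CC(C)=CC[C@@]2(C)C=C[C@](O[Si](CC)(CC)CC)(C(C)C)[C@H]12 | intermediate
23 | (3R,3aR,8aS)-6,8a-dimethyl-3-(propan-2-yl)-3-(triethylsilyloxy)-3a,5,8,8a-tetrahydroazulen-4(3H)-one | CC1=CC[C@@]2(C)C=C[C@](O[Si](CC)(CC)CC)(C(C)C)[C@@H]2C(=O)C1 | intermediate
24 | (3R,3aS,4R,8aS)-6,8a-dimethyl-3-(propan-2-yl)-3-(triethylsilyloxy)-3,3a,4,5,8,8a-hexahydroazulen-4-ol | CC1=CC[C@@]2(C)C=C[C@](O[Si](CC)(CC)CC)(C(C)C)[C@@H]2[C@H](O)C1 | intermediate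
25 | 4-(tert-butyldimethylsilyloxy)benzoic acid | CC(C)(C)[Si](C)(C)Oc1ccc(cc1)C(O)=O | starting material
26 | 4-(tert-butyldimethylsilyloxy)benzoic 2,4,6-trichlorobenzoic anhydride | CC(C)(C)[Si](C)(C)Oc1ccc(cc1)C(=O)OC(=O)c1c(Cl)cc(Cl)cc1Cl | intermediate
27 | (3R,3aS,4R,8aS)-6,8a-dimethyl-3-(propan-2-yl)-3-(triethylsilyloxy)-3,3a,4,5,8,8a-hexahydroazulen-4-yl 4-(tert-butyldimethylsilyloxy)benzoate | CC1=CC[C@@]2(C)C=C[C@](O[Si](CC)(CC)CC)(C(C)C)[C@@H]2[C@H](OC(=O)c2ccc(O[Si](C)(C)C(C)(C)C)cc2)C1 | intermediate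
28 | (3R,3aS,4R,8aS)-3-hydroxy-6,8a-dimethyl-3-(propan-2-yl)-3,3a,4,5,8,8a-hexahydroazulen-4-yl 4-hydroxybenzoate | CC1=CC[C@@]2(C)C=C[C@](O)(C(C)C)[C@@H]2[C@H](OC(=O)c2ccc(O)cc2)C1 | intermediate
29 | (3S,3aS,4R,8aR)-3-hydroxy-6,8a-dimethyl-3-(propan-2-yl)-1,2,3,3a,4,5,8,8a-octahydroazulen-4-yl 4-hydroxybenzoate | CC1=CC[C@@]2(C)CC[C@](O)(C(C)C)[C@@H]2[C@H](OC(=O)c2ccc(O)cc2)C1 | target

**Totals.** 17 steps; longest linear sequence 17 steps (1 → 29).

**Steps most likely to fail**

1. Step 9. The carbenoid may take the arene face that puts the small silyloxy group, rather than isopropyl, beside the new quaternary carbon. That is the preference known for benzylic substituents in this reaction class, and it would give the C4 epimer of 17; 1,2-hydride shift to the enone is the second loss channel. The fallback is a stereochemical relay that lets this preference work for the route and corrects C7 at the end. It sets out from 4: allylation with the (S,S)-antipode of 5 gives the enantiomeric diol F1. The operations of steps 3–8 then give the silyl ether F2, the bis-silyl ether F3, the aldehyde F4, the alcohol F5, the ketone F6 and the (R)-diazoketone F7. Cyclisation with the same copper catalyst, now acting with the substrate, should give the C7-epimeric trienone F8 with C4 as in 17. Steps 10–15 give the triflate F9, the tetraene F10, the dienone F11, the β,γ-enone F12, the alcohol F13 and the ester F14, and step 16 gives the 7-epi diol ester F15. C7 is then inverted under control of the C4 methyl. Pyridinium chlorochromate, C5H5NH[CrO3Cl], in CH2Cl2 (Babler–Dauben oxidative transposition of the tertiary allylic alcohol) gives the cyclopentenone F16. H2O2/NaOH in MeOH at 0 °C (Weitz–Scheffer epoxidation from the face opposite the angular methyl and the C9 ester) gives the epoxy ketone F17. N2H4·H2O with AcOH in MeOH (Wharton transposition) returns the C5=C6 alkene and the C7 alcohol trans to the C4 methyl. The fallback comes back to the route at 28.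

2. Step 12. Protonation of enolate 20 from the wrong face, or later enolisation of the doubly activated C8–H of dienone 21, would give the cis-fused ketone, and the same enolate can expel the C7 silyloxy group. The fallback sets out from 19 and changes the order of events. (η6-Naphthalene)Cr(CO)3 (10 mol %) under H2 (50 bar) in THF at 40 °C should add hydrogen 1,4 across the less substituted s-cis diene C3=C2–C1=C10, giving the silyl enol ether F18 with the C1=C2 alkene already in place. Bu4NF/AcOH at −78 °C then protonates a simple, non-conjugated ketone enolate at C8. This bypasses both dienone 21 and the dissolving-metal step, and the fallback comes back at 23.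

3. Step 2. Allyl transfer to the branched isopropyl ketone may be slow or incompletely enantioselective. The fallback sets out from 4. Allylmagnesium bromide (2.2 equiv, THF, 0 °C) gives the racemic diol F19. Acylation of the phenol with (1S)-camphanic chloride (Et3N, DMAP, CH2Cl2) gives two diastereomeric aryl esters that are separated by crystallisation or chromatography. The camphanate of the (S)-carbinol F20 is cleaved with K2CO3 in MeOH, and the fallback comes back at 7.

**Further compounds**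

F1 | step 9 | (R)-2-(3-hydroxy-2-methylhex-5-en-3-yl)-5-methylphenol (enantiomer of 7) | C=CC[C@@](O)(C(C)C)c1ccc(C)cc1O
F2 | step 9 | enantiomer of 8 | C=CC[C@@](O)(C(C)C)c1ccc(C)cc1O[Si](C)(C)C(C)(C)C
F3 | step 9 | enantiomer of 9 | C=CC[C@@](O[Si](CC)(CC)CC)(C(C)C)c1ccc(C)cc1O[Si](C)(C)C(C)(C)C
F4 | step 9 | enantiomer of 10 | O=CC[C@@](O[Si](CC)(CC)CC)(C(C)C)c1ccc(C)cc1O[Si](C)(C)C(C)(C)C
F5 | step 9 | (5R) counterpart of 12 (C3 epimers) | CCC(O)C[C@@](O[Si](CC)(CC)CC)(C(C)C)c1ccc(C)cc1O[Si](C)(C)C(C)(C)C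
F6 | step 9 | enantiomer of 13 | CCC(=O)C[C@@](O[Si](CC)(CC)CC)(C(C)C)c1ccc(C)cc1O[Si](C)(C)C(C)(C)C
F7 | step 9 | enantiomer of 15 | CC(=[N+]=[N-])C(=O)C[C@@](O[Si](CC)(CC)CC)(C(C)C)c1ccc(C)cc1O[Si](C)(C)C(C)(C)C
F8 | step 9 | C7 epimer of 17 | CC1=CC(O[Si](C)(C)C(C)(C)C)=C2[C@](O[Si](CC)(CC)CC)(C(C)C)CC(=O)[C@]2(C)C=C1
F9 | step 9 | C7 epimer of 18 | CC1=CC(O[Si](C)(C)C(C)(C)C)=C2[C@](O[Si](CC)(CC)CC)(C(C)C)C=C(OS(=O)(=O)C(F)(F)F)[C@]2(C)C=C1
F10 | step 9 | C7 epimer of 19 | CC1=CC(O[Si](C)(C)C(C)(C)C)=C2[C@](O[Si](CC)(CC)CC)(C(C)C)C=C[C@]2(C)C=C1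
F11 | step 9 | C7 epimer of 21 | CC1=CC(=O)[C@H]2[C@](O[Si](CC)(CC)CC)(C(C)C)C=C[C@]2(C)C=C1
F12 | step 9 | C7 epimer of 23 | CC1=CC[C@@]2(C)C=C[C@@](O[Si](CC)(CC)CC)(C(C)C)[C@@H]2C(=O)C1
F13 | step 9 | C7 epimer of 24 | CC1=CC[C@@]2(C)C=C[C@@](O[Si](CC)(CC)CC)(C(C)C)[C@@H]2[C@H](O)C1
F14 | step 9 | C7 epimer of 27 | CC1=CC[C@@]2(C)C=C[C@@](O[Si](CC)(CC)CC)(C(C)C)[C@@H]2[C@H](OC(=O)c2ccc(O[Si](C)(C)C(C)(C)C)cc2)C1
F15 | step 9 | C7 epimer of 28 | CC1=CC[C@@]2(C)C=C[C@@](O)(C(C)C)[C@@H]2[C@H](OC(=O)c2ccc(O)cc2)C1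
F16 | step 9 | cyclopentenone: C5 ketone, C6=C7 alkene bearing isopropyl, C8, C9 and C4 as in 28 | CC1=CC[C@@]2(C)C(=O)C=C(C(C)C)[C@@H]2[C@H](OC(=O)c2ccc(O)cc2)C1
F17 | step 9 | C6–C7 epoxy ketone of F16, epoxide oxygen trans to the C4 methyl | CC1=CC[C@@]2(C)C(=O)[C@H]3O[C@@]3(C(C)C)[C@@H]2[C@H](OC(=O)c2ccc(O)cc2)C1
F18 | step 12 | C8=C9 tert-butyldimethylsilyl enol ether with C1=C2 and C5=C6 alkenes and C7 triethylsilyl ether | CC1=CC[C@@]2(C)C=C[C@](O[Si](CC)(CC)CC)(C(C)C)C2=C(O[Si](C)(C)C(C)(C)C)C1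
F19 | step 2 | racemic 2-(3-hydroxy-2-methylhex-5-en-3-yl)-5-methylphenol | C=CCC(O)(C(C)C)c1ccc(C)cc1O
F20 | step 2 | 2-[(3S)-3-hydroxy-2-methylhex-5-en-3-yl]-5-methylphenyl (1S)-camphanate | C=CC[C@](O)(C(C)C)c1ccc(C)cc1OC(=O)[C@@]12CC[C@@](C)(C(=O)O1)C2(C)C
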